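**Plan**

1. Retrosynthesis: the C11=C12 and C11'=C12' alkenes are cut first (two Wittig disconnections), giving a ring C15 phosphonium salt, the C10 trienedial and a ψ-end C15 phosphonium salt. In the ring half the C9–C10 bond (vinyl addition), the C7=C8 alkene (HWE) and finally the C3–O and C4–O bonds are then cut.
2. Forward: the six-membered ring is bought with safranal and is never closed. The chain is joined as ψ-C15 + C10 → C25 aldehyde, then ring C15 + C25 → C40, so the ring half enters at the penultimate step.
3. Enabling feature (carotenoid numbering: ring C1 CMe2, C2 CH2, C3 and C4 carbinols, C5=C6 ring alkene): the trans-3,4-diol beside C5=C6 is the pattern left by anti addition of two hydroxyls to a cis C3=C4 alkene. The cyclohexa-1,3-diene ring of safranal carries exactly this alkene, conjugated with C5=C6.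
4. Stereochemistry: C3 and C4 are created together by one catalyst-controlled epoxidation of C3=C4 (cis-epoxide, 3R,4S). Water then opens the allylic C4–O bond with inversion (3R,4R). The chain alkenes are E from HWE, allylic transposition and Wittig steps with thermal Z to E equilibration.

Key step: step 3

Assumption: pseudoionone is used as its (3E,5E) isomer, with any 5Z material removed when salt 14 is crystallised; the (S,S) sense of the epoxidation catalyst is assigned by analogy with indene, and the mirror-image catalyst would be used if diol 5 proved to be the (3S,4S) enantiomer.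

Ring positions are given in carotenoid numbering throughout. All polyene steps are run under argon in dim light.

**Route**

Step 1
Reactants: 1 safranal (2,6,6-trimethylcyclohexa-1,3-diene-1-carbaldehyde)
Product: 2 safranic acid (2,6,6-trimethylcyclohexa-1,3-diene-1-carboxylic acid)
Conditions: NaClO2, NaH2PO4, 2-methylbut-2-ene, t-BuOH/H2O, 0 °C to rt
Reagents that add atoms: sodium chlorite, [Na+].[O-]Cl=O
Why: Pinnick oxidation, in which chlorous acid adds to the hindered enal and fragments to the acid while 2-methylbut-2-ene traps the hypochlorous acid that would otherwise attack the diene.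

Step 2
Reactants: 2 safranic acid
Product: 3 methyl safranate (methyl 2,6,6-trimethylcyclohexa-1,3-diene-1-carboxylate)
Conditions: MeI, K2CO3, DMF, rt
Reagents that add atoms: iodomethane, CI
Why: SN2 O-alkylation of the carboxylate, which should work on this doubly flanked acid where Fischer esterification at the carbonyl carbon would be slow.

Step 3
Reactants: 3 methyl safranate
Product: 4 methyl (1S,6R)-2,4,4-trimethyl-7-oxabicyclo[4.1.0]hept-2-ene-3-carboxylate (cis-3,4-epoxide; carotenoid C3 R, C4 S)
Conditions: (S,S)-N,N'-bis(3,5-di-tert-butylsalicylidene)-1,2-cyclohexanediaminomanganese chloride (4 mol%), 4-phenylpyridine N-oxide (20 mol%), aq NaOCl buffered to pH 11.3 with Na2HPO4, CH2Cl2, 0 °C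
Reagents that add atoms: sodium hypochlorite, [Na+].[O-]Cl
Why: Hypochlorite oxidises the trivalent manganese salen complex to a pentavalent oxomanganese species, and the C3=C4 alkene approaches it side-on over the chiral diamine bridge so that oxygen is passed to one enantiotopic face, forming the C3–O and C4–O bonds in a stepwise transfer whose ring-bound intermediate can only collapse to the cis-epoxide. The closest known reaction is the Jacobsen–Katsuki epoxidation of conjugated cis-disubstituted cyclic alkenes (indene, 2,2-dimethylchromenes, cyclic 1,3-dienes) and of dienoates, which are oxidised at the alkene remote from the ester. The only ring formed is the oxirane, closed by this [2+1] oxygen-atom transfer onto the existing six-membered ring, and no carbocycle is made. C3 and C4 are created together and both are fixed by the catalyst, since the C1 gem-dimethyl group makes the two diene faces enantiotopic; the (S,S) catalyst is chosen because it converts indene into (1S,2R)-indene oxide, which maps onto the 3R,4S epoxide when C5=C6 takes the place of the arene. The step needs site selectivity for C3=C4 over C5=C6, secured by the tetrasubstitution of C5=C6, its flanking gem-dimethyl group and its ester, and face selectivity, secured by the catalyst. The vinyl epoxide is acid-labile and should be carried on after filtration through triethylamine-deactivated silica.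

Step 4
Reactants: 4 cis-3,4-epoxide
Product: 5 methyl (3R,4R)-3,4-dihydroxy-2,6,6-trimethylcyclohex-1-ene-1-carboxylate
Conditions: HClO4 (5 mol%), THF/H2O, 0 °C to rt
Reagents that add atoms: water, O
Why: Acid-catalysed anti opening of a vinyl epoxide, in which water attacks the protonated oxirane at allylic C4 (assisted by the C5=C6 π bond and not shielded by the axial C1 methyl that hinders axial approach to C3), so that C4 is inverted from S to R while the untouched C3–O bond keeps C3 as R, and the ester keeps cation character low enough for clean inversion to the trans diol.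

Step 5
Reactants: 5 (3R,4R)-diol ester
Product: 6 methyl (3R,4R)-3,4-bis(tert-butyldimethylsilyloxy)-2,6,6-trimethylcyclohex-1-ene-1-carboxylate
Conditions: TBSOTf, 2,6-lutidine, CH2Cl2, 0 °C to rt
Reagents that add atoms: tert-butyldimethylsilyl trifluoromethanesulfonate, CC(C)(C)[Si](C)(C)OS(=O)(=O)C(F)(F)F
Why: Silylation with the silyl triflate is reactive enough to cap both secondary hydroxyls, including the hindered allylic C4 one, and no C–O bond is broken so both stereocentres are kept.

Step 6
Reactants: 6 bis-silyl ether ester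
Product: 7 [(3R,4R)-3,4-bis(tert-butyldimethylsilyloxy)-2,6,6-trimethylcyclohex-1-en-1-yl]methanol
Conditions: i-Bu2AlH (3 equiv), toluene, −78 to 0 °C; then aq potassium sodium tartrate
Reagents that add atoms: none
Why: Hydride reduction of the hindered conjugated ester by the small Lewis-acidic aluminium hydride should stop cleanly at the allylic alcohol and leave the silyl ethers untouched.

Step 7
Reactants: 7 allylic alcohol
Product: 8 (3R,4R)-3,4-bis(tert-butyldimethylsilyloxy)-2,6,6-trimethylcyclohex-1-ene-1-carbaldehyde
Conditions: MnO2 (activated, excess), CH2Cl2, rt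
Reagents that add atoms: none
Why: Allylic oxidation with MnO2 is selective for the primary allylic alcohol and cannot over-oxidise, as is usual for cyclogeraniol-type alcohols.

Step 8
Reactants: 8 ring aldehyde
Product: 9 (3E)-4-[(3R,4R)-3,4-bis(tert-butyldimethylsilyloxy)-2,6,6-trimethylcyclohex-1-en-1-yl]but-3-en-2-one
Conditions: (EtO)2P(O)CH2COCH3, NaH, THF, 0 to 50 °C
Reagents that add atoms: diethyl (2-oxopropyl)phosphonate, CCOP(=O)(CC(C)=O)OCC
Why: Horner–Wadsworth–Emmons olefination with a small stabilised phosphonate anion, which reaches the flanked aldehyde, gives the E-enone under thermodynamic control and is mild enough to leave the γ-positions and the silyl ethers alone.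

Step 9
Reactants: 9 ring enone
Product: 10 (1E)-1-[(3R,4R)-3,4-bis(tert-butyldimethylsilyloxy)-2,6,6-trimethylcyclohex-1-en-1-yl]-3-methylpenta-1,4-dien-3-ol (both epimers at the new carbinol carbon)
Conditions: CH2=CHMgBr, THF, −20 to 0 °C; then aq NH4Cl
Reagents that add atoms: vinylmagnesium bromide, C=C[Mg]Br
Why: Grignard 1,2-addition to an ionone-type enone, whose β-carbon is shielded by the ring, gives the tertiary bis-allylic alcohol, and the new carbinol centre needs no control because it is removed in the next step.

Step 10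
Reactants: 10 tertiary bis-allylic alcohol
Product: 11 [(2E,4E)-5-[(3R,4R)-3,4-bis(tert-butyldimethylsilyloxy)-2,6,6-trimethylcyclohex-1-en-1-yl]-3-methylpenta-2,4-dien-1-yl]triphenylphosphonium bromide
Conditions: PPh3·HBr, CH2Cl2, 0 °C to rt
Reagents that add atoms: triphenylphosphine hydrobromide, [Br-].[PH+](c1ccccc1)(c1ccccc1)c1ccccc1
Why: The tertiary alcohol ionises to a pentadienyl cation that PPh3 captures at the unhindered primary terminus (SN1 with allylic transposition, the standard vinyl-ionol to C15 Wittig salt conversion), the conjugated 2E,4E salt being thermodynamically favoured, while the aprotic solvent and low temperature should spare the silyl ethers.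

Step 11
Reactants: 12 pseudoionone ((3E,5E)-6,10-dimethylundeca-3,5,9-trien-2-one)
Product: 13 (4E,6E)-3,7,11-trimethyldodeca-1,4,6,10-tetraen-3-ol
Conditions: CH2=CHMgBr, THF, 0 °C; then aq NH4Cl
Reagents that add atoms: vinylmagnesium bromide, C=C[Mg]Br
Why: Grignard 1,2-addition to the dienone carbonyl gives the tertiary bis-allylic alcohol, whose configuration is irrelevant because it is lost in the next step.

Step 12
Reactants: 13 tertiary alcohol of the ψ series
Product: 14 [(2E,4E,6E)-3,7,11-trimethyldodeca-2,4,6,10-tetraen-1-yl]triphenylphosphonium bromide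
Conditions: PPh3·HBr, MeOH, rt; crystallisation
Reagents that add atoms: triphenylphosphine hydrobromide, [Br-].[PH+](c1ccccc1)(c1ccccc1)c1ccccc1
Why: The same SN1 allylic transposition with phosphine capture at the primary terminus gives the conjugated all-E salt, which crystallisation should free from Z isomers.

Step 13
Reactants: 14 ψ-C15 phosphonium bromide; 15 (2E,4E,6E)-2,7-dimethylocta-2,4,6-trienedial (3 equiv)
Product: 18 all-E apo-12'-lycopenal [(2E,4E,6E,8E,10E,12E,14E)-2,7,11,15,19-pentamethylicosa-2,4,6,8,10,12,14,18-octaenal], via ψ-C15 phosphorus ylide 16 (not isolated), via 8Z aldehyde isomer 17 (not isolated)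
Conditions: NaOMe, CH2Cl2/MeOH, 0 °C to rt, slow addition of salt and base to the dial; then heptane, reflux
Reagents that add atoms: none
Why: Wittig olefination of one of the two equivalent aldehyde groups of the dial, kept in excess to suppress double condensation, by the semistabilised allylic ylide forms C11'=C12' as an E/Z mixture, and the hindered Z isomer (cis bond next to the C13' methyl) should relax thermally to the all-E polyenal.

Step 14
Reactants: 11 ring C15 phosphonium bromide; 18 all-E apo-12'-lycopenal
Product: 21 (3R,4R)-3,4-bis(tert-butyldimethylsilyloxy)-β,ψ-carotene (all-E), via ring C15 phosphorus ylide 19 (not isolated), via 11Z carotene isomer 20 (not isolated)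
Conditions: NaOMe, CH2Cl2/MeOH, 0 °C to rt; then heptane, reflux
Reagents that add atoms: none
Why: Wittig olefination of the C25 polyenal by the allylic ylide forms C11=C12 and completes the C40 chain, methoxide leaves the secondary silyl ethers intact, and the hindered 11Z isomer should equilibrate thermally to the all-E polyene without touching C3 or C4.

Step 15
Reactants: 21 bis-silyl ether of the target
Product: 22 (3R,4R)-β,ψ-carotene-3,4-diol (CNP0310445.1)
Conditions: Bu4NF, THF, 0 °C to rt
Reagents that add atoms: none
Why: Fluoride cleaves both Si–O bonds under non-acidic conditions, which should spare the polyene and the acid-sensitive allylic C4 carbinol and leave both stereocentres unchanged.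

**Compound list**

1 | safranal (2,6,6-trimethylcyclohexa-1,3-diene-1-carbaldehyde) | CC1=C(C=O)C(C)(C)CC=C1 | starting material
2 | safranic acid (2,6,6-trimethylcyclohexa-1,3-diene-1-carboxylic acid) | CC1=C(C(=O)O)C(C)(C)CC=C1 | intermediate
3 | methyl safranate (methyl 2,6,6-trimethylcyclohexa-1,3-diene-1-carboxylate) | COC(=O)C1=C(C)C=CCC1(C)C | intermediate
4 | methyl (1S,6R)-2,4,4-trimethyl-7-oxabicyclo[4.1.0]hept-2-ene-3-carboxylate (cis-3,4-epoxide, carotenoid C3 R, C4 S) | COC(=O)C1=C(C)[C@@H]2O[C@@H]2CC1(C)C | intermediate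
5 | methyl (3R,4R)-3,4-dihydroxy-2,6,6-trimethylcyclohex-1-ene-1-carboxylate | COC(=O)C1=C(C)[C@@H](O)[C@H](O)CC1(C)C | intermediate
6 | methyl (3R,4R)-3,4-bis(tert-butyldimethylsilyloxy)-2,6,6-trimethylcyclohex-1-ene-1-carboxylate | COC(=O)C1=C(C)[C@@H](O[Si](C)(C)C(C)(C)C)[C@H](O[Si](C)(C)C(C)(C)C)CC1(C)C | intermediate
7 | [(3R,4R)-3,4-bis(tert-butyldimethylsilyloxy)-2,6,6-trimethylcyclohex-1-en-1-yl]methanol | OCC1=C(C)[C@@H](O[Si](C)(C)C(C)(C)C)[C@H](O[Si](C)(C)C(C)(C)C)CC1(C)C | intermediate
8 | (3R,4R)-3,4-bis(tert-butyldimethylsilyloxy)-2,6,6-trimethylcyclohex-1-ene-1-carbaldehyde | O=CC1=C(C)[C@@H](O[Si](C)(C)C(C)(C)C)[C@H](O[Si](C)(C)C(C)(C)C)CC1(C)C | intermediate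
9 | (3E)-4-[(3R,4R)-3,4-bis(tert-butyldimethylsilyloxy)-2,6,6-trimethylcyclohex-1-en-1-yl]but-3-en-2-one | CC(=O)/C=C/C1=C(C)[C@@H](O[Si](C)(C)C(C)(C)C)[C@H](O[Si](C)(C)C(C)(C)C)CC1(C)C | intermediate
10 | (1E)-1-[(3R,4R)-3,4-bis(tert-butyldimethylsilyloxy)-2,6,6-trimethylcyclohex-1-en-1-yl]-3-methylpenta-1,4-dien-3-ol (epimers at the chain carbinol) | C=CC(C)(O)/C=C/C1=C(C)[C@@H](O[Si](C)(C)C(C)(C)C)[C@H](O[Si](C)(C)C(C)(C)C)CC1(C)C | intermediate
11 | [(2E,4E)-5-[(3R,4R)-3,4-bis(tert-butyldimethylsilyloxy)-2,6,6-trimethylcyclohex-1-en-1-yl]-3-methylpenta-2,4-dien-1-yl]triphenylphosphonium bromide | [Br-].c1ccccc1[P+](c1ccccc1)(c1ccccc1)C/C=C(C)/C=C/C1=C(C)[C@@H](O[Si](C)(C)C(C)(C)C)[C@H](O[Si](C)(C)C(C)(C)C)CC1(C)C | intermediate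
12 | pseudoionone ((3E,5E)-6,10-dimethylundeca-3,5,9-trien-2-one) | CC(C)=CCC/C(C)=C/C=C/C(C)=O | starting material
13 | (4E,6E)-3,7,11-trimethyldodeca-1,4,6,10-tetraen-3-ol | CC(C)=CCC/C(C)=C/C=C/C(C)(O)C=C | intermediate
14 | [(2E,4E,6E)-3,7,11-trimethyldodeca-2,4,6,10-tetraen-1-yl]triphenylphosphonium bromide | [Br-].CC(C)=CCC/C(C)=C/C=C/C(C)=C/C[P+](c1ccccc1)(c1ccccc1)c1ccccc1 | intermediate
15 | (2E,4E,6E)-2,7-dimethylocta-2,4,6-trienedial | O=C/C(C)=C/C=C/C=C(C)/C=O | starting material
16 | [(2E,4E,6E)-3,7,11-trimethyldodeca-2,4,6,10-tetraen-1-ylidene]triphenylphosphorane (formed in the flask, not isolated) | CC(C)=CCC/C(C)=C/C=C/C(C)=C/C=P(c1ccccc1)(c1ccccc1)c1ccccc1 | intermediate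
17 | (2E,4E,6E,8Z,10E,12E,14E)-2,7,11,15,19-pentamethylicosa-2,4,6,8,10,12,14,18-octaenal (formed in the flask, not isolated) | CC(C)=CCC/C(C)=C/C=C/C(C)=C/C=C\C(C)=C\C=C\C=C(C)\C=O | intermediate
18 | all-E apo-12'-lycopenal, (2E,4E,6E,8E,10E,12E,14E)-2,7,11,15,19-pentamethylicosa-2,4,6,8,10,12,14,18-octaenal | CC(C)=CCC/C(C)=C/C=C/C(C)=C/C=C/C(C)=C/C=C/C=C(C)/C=O | intermediate
19 | [(2E,4E)-5-[(3R,4R)-3,4-bis(tert-butyldimethylsilyloxy)-2,6,6-trimethylcyclohex-1-en-1-yl]-3-methylpenta-2,4-dien-1-ylidene]triphenylphosphorane (formed in the flask, not isolated) | c1ccccc1P(c1ccccc1)(c1ccccc1)=C/C=C(C)/C=C/C1=C(C)[C@@H](O[Si](C)(C)C(C)(C)C)[C@H](O[Si](C)(C)C(C)(C)C)CC1(C)C | intermediate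
20 | (11Z)-(3R,4R)-3,4-bis(tert-butyldimethylsilyloxy)-β,ψ-carotene (formed in the flask, not isolated) | CC(C)=CCC/C(C)=C/C=C/C(C)=C/C=C/C(C)=C/C=C/C=C(C)/C=C\C=C(C)\C=C\C1=C(C)[C@@H](O[Si](C)(C)C(C)(C)C)[C@H](O[Si](C)(C)C(C)(C)C)CC1(C)C | intermediate
21 | all-E (3R,4R)-3,4-bis(tert-butyldimethylsilyloxy)-β,ψ-carotene | CC(C)=CCC/C(C)=C/C=C/C(C)=C/C=C/C(C)=C/C=C/C=C(C)/C=C/C=C(C)/C=C/C1=C(C)[C@@H](O[Si](C)(C)C(C)(C)C)[C@H](O[Si](C)(C)C(C)(C)C)CC1(C)C | intermediate
22 | (3R,4R)-β,ψ-carotene-3,4-diol (CNP0310445.1) | CC(C)=CCC/C(C)=C/C=C/C(C)=C/C=C/C(C)=C/C=C/C=C(C)/C=C/C=C(C)/C=C/C1=C(C)[C@@H](O)[C@H](O)CC1(C)C | target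

**Step count**

Total: 15 steps. Longest linear sequence: 12 steps (steps 1–10, 14 and 15, from safranal); the ψ-end branch (steps 11–13) joins at step 14.

**Steps most likely to fail**

Step 3. The oxygen transfer may discriminate poorly between the two faces of this particular 1,3-diene, or some oxidation may occur at C5=C6, so that the epoxide is formed with insufficient enantiomeric purity. The fallback moves the source of chirality from the catalyst to an enzyme; it sets out from 3 and returns at 5. Buffered mCPBA in CH2Cl2 should epoxidise the electron-richer C3=C4 alkene to the racemic cis-epoxide F1, and dilute HClO4 in aqueous THF should open it to the racemic trans-diol F2 (in the racemic series the site of water attack is irrelevant). Candida antarctica lipase B with vinyl acetate in t-BuOMe should then acylate the less hindered C3 hydroxyl of one enantiomer, expected to be the R,R one by analogy with trans-cyclohexane-1,2-diol, giving the (3R,4R)-monoacetate F3. This is separated from the slow-reacting (3S,4S)-diol and methanolysed with K2CO3 in MeOH to 5.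

Step 4. Water may attack C3 in competition with C4, which would deliver the mirror-image diol and erode enantiomeric purity, or the protonated vinyl epoxide may rearrange before it is trapped. The fallback changes the electronic character of the substrate before the opening; it sets out from 4 and returns at 8. i-Bu2AlH at −78 °C should reduce the γ,δ-epoxy enoate to the epoxy allylic alcohol F4 without touching the oxirane. With the ester gone the C5=C6 alkene is electron-rich, so buffered aqueous THF at pH 4–5 should cleave only the allylic C4–O bond, water entering anti to the C3 oxygen to give triol F5. TEMPO with PhI(OAc)2 should oxidise only the primary allylic alcohol to the dihydroxy aldehyde F6, and TBSOTf with 2,6-lutidine should then give 8.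

Step 10. The acid may remove a silyl ether or ionise the allylic C4–O bond (pseudoaxial in the bis-silyl ether) with elimination towards a 3,4-didehydro or retro system while the tertiary alcohol is converted. The fallback avoids acid altogether; it sets out from 9 and returns at 11. Horner–Wadsworth–Emmons reaction of 9 with triethyl phosphonoacetate (NaH, THF) should give the trienoate F7, from which the minor 9Z isomer is separated. i-Bu2AlH should reduce it to the C15 allylic alcohol F8, CBr4/PPh3 should convert this under neutral Appel conditions into the allylic bromide F9, and PPh3 in ethyl acetate should quaternise the bromide to 11.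

**Further compounds**

F1 | step 3 | racemic methyl 2,4,4-trimethyl-7-oxabicyclo[4.1.0]hept-2-ene-3-carboxylate (cis-epoxide, both enantiomers written) | COC(=O)C1=C(C)[C@@H]2O[C@@H]2CC1(C)C.COC(=O)C1=C(C)[C@H]2O[C@H]2CC1(C)C
F2 | step 3 | racemic methyl trans-3,4-dihydroxy-2,6,6-trimethylcyclohex-1-ene-1-carboxylate (both enantiomers written) | COC(=O)C1=C(C)[C@@H](O)[C@H](O)CC1(C)C.COC(=O)C1=C(C)[C@H](O)[C@@H](O)CC1(C)C
F3 | step 3 | methyl (3R,4R)-4-acetoxy-3-hydroxy-2,6,6-trimethylcyclohex-1-ene-1-carboxylate (acetate on carotenoid C3) | COC(=O)C1=C(C)[C@@H](O)[C@H](OC(C)=O)CC1(C)C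
F4 | step 4 | [(1S,6R)-2,4,4-trimethyl-7-oxabicyclo[4.1.0]hept-2-en-3-yl]methanol | OCC1=C(C)[C@@H]2O[C@@H]2CC1(C)C
F5 | step 4 | (1R,2R)-4-(hydroxymethyl)-3,5,5-trimethylcyclohex-3-ene-1,2-diol | OCC1=C(C)[C@@H](O)[C@H](O)CC1(C)C
F6 | step 4 | (3R,4R)-3,4-dihydroxy-2,6,6-trimethylcyclohex-1-ene-1-carbaldehyde | O=CC1=C(C)[C@@H](O)[C@H](O)CC1(C)C
F7 | step 10 | ethyl (2E,4E)-5-[(3R,4R)-3,4-bis(tert-butyldimethylsilyloxy)-2,6,6-trimethylcyclohex-1-en-1-yl]-3-methylpenta-2,4-dienoate | CCOC(=O)/C=C(C)/C=C/C1=C(C)[C@@H](O[Si](C)(C)C(C)(C)C)[C@H](O[Si](C)(C)C(C)(C)C)CC1(C)C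
F8 | step 10 | (2E,4E)-5-[(3R,4R)-3,4-bis(tert-butyldimethylsilyloxy)-2,6,6-trimethylcyclohex-1-en-1-yl]-3-methylpenta-2,4-dien-1-ol | OC/C=C(C)/C=C/C1=C(C)[C@@H](O[Si](C)(C)C(C)(C)C)[C@H](O[Si](C)(C)C(C)(C)C)CC1(C)C
F9 | step 10 | (2E,4E)-1-bromo-5-[(3R,4R)-3,4-bis(tert-butyldimethylsilyloxy)-2,6,6-trimethylcyclohex-1-en-1-yl]-3-methylpenta-2,4-diene | BrC/C=C(C)/C=C/C1=C(C)[C@@H](O[Si](C)(C)C(C)(C)C)[C@H](O[Si](C)(C)C(C)(C)C)CC1(C)C
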